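In a one-step world with [incoming ligand] held steady, the starting complex loses the same fraction every hour, and one constant would carry you from a run to the next flask. So first ask whether the charge of starting complex matters at the start.

| setting | dawn | winter | flask |
|---|---|---|---|
| starting complex | 28 mM | 44 mM | 20 mM |
| incoming ligand | 24 mM | 24 mM | 24.0 mM |
| scavenger | 10 mM | 10 mM | 10.0 mM |
| remark | run made earlier | run made earlier |  |
| time |  |  | 40 h |

| run | time / h | starting complex / % | complex with one exchanged / % |
|---|---|---|---|
| dawn | 6.00 | 88.7 | 11.0 |
| dawn | 12.0 | 81.7 | 19.1 |
| dawn | 20.0 | 75.0 | 24.6 |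
| dawn | 25.0 | 72.2 | 27.1 |
| winter | 3.00 | 93.6 | 5.7 |
| winter | 8.00 | 87.3 | 13.1 |
| winter | 15.0 | 82.4 | 17.1 |
| winter | 25.0 | 76.9 | 24.0 |

(standard deviation of a reading: 0.5 percentage points)

- part of the starting complex that has reacted at 40 h
- share of free incoming ligand in free incoming ligand and idle adduct together, at 40 h

The first readings give an apparent first-order constant of 0.0200 h⁻¹ in the dawn run and 0.0220 h⁻¹ in the winter run, so the larger charge of the winter run shows no clear change at the start.

Does the constant last? Define the run constant as the logarithm of charged over remaining starting complex, divided by the time elapsed. For the dawn run at 25.0 h it reads 0.0130 h⁻¹, which is less than at the start. The winter run reads 0.0105 h⁻¹, lower still.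

So which value suits this flask? Its smaller charge pushes the run constant up, and its longer time pushes it down. I let these cancel and keep the dawn value, which gives 40.5% reacted by 40 h.

The forecast says 40%, reading the slowing thus: “This suggests inhibition by released material”. Its 70% for the free share is, in its own word, a guess, and I have no reckoning for that share.

The flask gives 37.8% reacted and a free share of 84.8%. In this flask 28% of the incoming ligand stays free against 62% of the starting complex, with idle adduct at 1.19 mM. Its run constant is 0.0119 h⁻¹, a factor 0.915 of the dawn reading, so the two pushes did not quite cancel.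

    scavenger + leaving ligand → scavenged by-product (k = 1.20 M⁻¹ min⁻¹)
    starting complex + incoming ligand ⇌ leaving ligand + complex with one exchanged (K = 7.00, k = 0.0180 M⁻¹ min⁻¹)
    leaving ligand + incoming ligand ⇌ idle adduct, settled at all times (K = 470 M⁻¹)
    complex with one exchanged + incoming ligand ⇌ leaving ligand + complex with two exchanged (K = 1.30, k = 0.00130 M⁻¹ min⁻¹)
    incoming ligand ⇌ dormant form (K = 1.30, k = 5.90 × 10⁻⁴ min⁻¹)

Now take the same flask with 96 mM of incoming ligand instead. Scaling the dawn run constant with that charge, an assumption since both runs held 24 mM, gives 0.0520 h⁻¹ and so 87.5% reacted. The computed result is 86.3%.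

(The data were computed for an exercise, and the scatter is random.)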